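1. If the substrate had done nothing but close its ring, the yield of single ring would have stood at 100% at every charge, and if it had done nothing but react with itself, at 0%; those were my two extremes, and the runs had to lie between them.

| flask | substrate | remark | time |
|---|---|---|---|
| north-west | 0.15 M | run made earlier |  |
| south | 1 M | run made earlier |  |
| theta | 0.50 M |  | 1.0 h |
| gamma | 0.25 M |  | 1.0 h |
| beta | 1.5 M |  | 1.0 h |
| eta | 0.80 M |  | 1.0 h |

| run | time / min | single ring / % | substrate / % |
|---|---|---|---|
| north-west | 15.0 | 72.6 | 1.3 |
| north-west | 30.0 | 69.4 | 0 |
| north-west | 50.0 | 65.6 | 0.8 |
| north-west | 60.0 | 63.7 | 0 |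
| south | 5.00 | 27.6 | 6.7 |
| south | 12.0 | 32.4 | 0 |
| south | 25.0 | 32.6 | 0 |
| south | 60.0 | 28.3 | 0.6 |

(standard deviation of a reading: 1 percentage point)

1. all flasks from highest to lowest amount of single ring, in percent of the substrate charged, at 1.0 h (theta / gamma / beta / eta)
2. the same order at 6.0 min (theta / gamma / beta / eta)
3. the amount of single ring, in percent of the substrate charged of the flask you put first, at 1.0 h
4. the amount of single ring, in percent of the substrate charged of the flask you put last, at 1.0 h

- the numbers in the tables scatter with a standard deviation of 1 percentage point
- a reading or a percentage of single ring counts all its forms, free or not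

2. In the north-west run the substrate reading was 0% at 30.0 min, while single ring faded from 72.6% at 15.0 min to 63.7% at 60.0 min, which I read as a first-order fade of 0.00291 /min. Taking that fade back, I read starting yields of 75.8% at 0.15 M and 35.1% at 1 M, a fall with the charge that my first extreme could not give.

3. I let the share of substrate closing at each moment be 1/(1 + c(substrate)/c×), the ratio being the selectivity factor of the two paths. Integrated over a run, this gives the yield Y = ln(1 + x)/x, with x the charge over c×. Putting a trial x of 5 into ln(1 + x)/Y for the south run returned x = 5.11, so c× read 0.196 M, the crossing concentration as fitted to this run, the c(substrate) at which the closing share in my formula stands at 0.5, with every loss of substrate that grows with its concentration counted in the second path. For the north-west run this gave 74.3%, against the 75.8% I had read.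

4. With the fade over 1.0 h, I reckoned 54.1% for gamma and 23.7% for beta.

5. The forecast gave gamma > theta > eta > beta at 1.0 h and gamma > theta > eta > beta at 6.0 min, with 55% (52% to 58%) and 23% (20.5% to 25.5%), on the grounds of “a first-order ring closure competing with a second-order reaction of the substrate with itself”. My two figures differed slightly from its figures but lay inside its ranges.

6. The flasks gave gamma > theta > eta > beta and gamma > theta > eta > beta, with 54.9% and 22.3%, so the forecast held.

    substrate → single ring (k = 0.00370 /s)
    2 substrate → open dimer (k = 0.00730 /M/s)
    substrate + open dimer → open trimer (k = 0.0110 /M/s)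
    open dimer → ring dimer (k = 3.40 × 10⁻⁴ /s)
    single ring → over-reaction product (k = 5.70 × 10⁻⁵ /s)
    crystals ⇌ single ring, rate k6*(cs6 - [single ring]) while solid is left; crystals form when [single ring] > cs6 (solubility = 0.260 M, k = 0.00270 /s)
    substrate → decomposition product (k = 3.90 × 10⁻⁷ /s)

7. Gamma had not come to rest at 1.0 h: its substrate stood at 0%, but over 10.0 h its single ring went from 54.9% to 8.66% and its over-reaction product from 11.7% to 57.9%, while its open trimer stayed at 11.7%. The half-life of that fade in gamma, 3.4 h, is longer than the 1.0 h asked about. Beta held 46.5% open trimer and 5.28% crystals at 1.0 h, which c× does not show, and the step from open dimer to ring dimer made no difference to its single ring.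

8. For a further flask like beta but charged with 0.60 M, c× gave x = 3.06 and, with the fade, 38.4% at 1.0 h; the computed value was 37.6%.

(The earlier runs and the new flask were generated by integration on assumed constants, noise included.)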